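The pyranone (ring C) is cut at C4–C4a and O1–C8a. C4a and C8a are ortho neighbours in ring A, so the acyloxy group need not be installed at C8a. It is placed on the carbon that becomes C4a, in a 2,4,5-trimethoxyphenyl 3-arylpropiolate, and is relayed to the vicinal C–H position during ring formation. One bromine-atom cascade (addition at C3, ipso spirocyclisation, 1,2-acyloxy shift, rearomatisation) makes both bonds, closes the lactone, and turns a cheap 1,2,4,5-oxygenated arene into the scarce 5,7,8-pattern. The precursor carries the 3'-oxygen as a pivalate, because a benzyl ether would not tolerate bromine atoms. Bromine and pivalate are removed in one final telescoped operation.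

Key step: step 5

Remark: coumarin numbering is used (ring A = C4a–C8a, ring B = 4-aryl, ring C = pyranone). In the cascade, carbons C1, C6, C5, C4, C3, C2 of the phenyl ester become C4a, C8a, C8, C7, C6, C5. 5-Iodo-2-methoxyphenol is assumed to be a catalogue chemical.

Step 1
Reactants: 1 2,4,5-trimethoxybenzaldehyde
Product: 3 2,4,5-trimethoxyphenol, via aryl formate 2 (not isolated)
Conditions: mCPBA, CH2Cl2, 0 °C to rt; aq. Na2SO3/NaHCO3 wash; then cat. HCl, MeOH, rt, N2
Reagents that add atoms: mCPBA, O=C(OO)c1cccc(Cl)c1
Why: Baeyer–Villiger (Dakin-type) oxidation, in which the electron-rich aryl group migrates in the Criegee adduct to give formate 2, which shields the oxidation-prone phenol until the peracid is washed out and is then cleaved by acid-catalysed methanolysis under nitrogen.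

Step 2
Reactants: 4 5-iodo-2-methoxyphenol
Product: 5 5-iodo-2-methoxyphenyl pivalate
Conditions: PivCl, Et3N, cat. DMAP, CH2Cl2, 0 °C to rt
Reagents that add atoms: pivaloyl chloride, CC(C)(C)C(=O)Cl
Why: DMAP-catalysed O-acylation of a phenol, giving a hindered ester that has only strong C–H bonds, resists DBU and DMAP in the next steps, and lowers the electron density of ring B.

Step 3
Reactants: 5 5-iodo-2-methoxyphenyl pivalate; 6 propiolic acid
Product: 7 3-[4-methoxy-3-(pivaloyloxy)phenyl]prop-2-ynoic acid
Conditions: Pd(PPh3)4 (cat.), DBU, DMSO, 35 °C, N2; cold 1 M HCl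
Reagents that add atoms: none
Why: Copper-free Sonogashira-type coupling of an aryl iodide with propiolic acid as its DBU carboxylate, a known direct entry to arylpropiolic acids in which zerovalent palladium inserts only into the C–I bond and the low temperature holds back decarboxylation.

Step 4
Reactants: 7 3-[4-methoxy-3-(pivaloyloxy)phenyl]prop-2-ynoic acid; 3 2,4,5-trimethoxyphenol
Product: 8 2,4,5-trimethoxyphenyl 3-[4-methoxy-3-(pivaloyloxy)phenyl]prop-2-ynoate
Conditions: DCC, cat. DMAP, CH2Cl2, 0 °C to rt, N2
Reagents that add atoms: none
Why: Steglich esterification, the usual way to aryl 3-arylpropiolates, in which phenol and DMAP are present before DCC is added at 0 °C so that the activated acid is intercepted before the symmetric anhydride can build up and dimerise by dehydro-Diels–Alder reaction.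

Step 5
Reactants: 8 2,4,5-trimethoxyphenyl 3-[4-methoxy-3-(pivaloyloxy)phenyl]prop-2-ynoate
Product: 12 3-bromo-5,7,8-trimethoxy-4-[4-methoxy-3-(pivaloyloxy)phenyl]coumarin, via vinyl radical 9 (not isolated), via spiro cyclohexadienyl radical 10 (not isolated), via acyloxyl radical 11 (not isolated)
Conditions: Bu4NBr (1.2 equiv), K2S2O8 (2 equiv), 4 Å MS, dry 1,2-dichloroethane, 90 °C, N2
Reagents that add atoms: tetrabutylammonium bromide, CCCC[N+](CCCC)(CCCC)CCCC.[Br-]
Why: Persulfate oxidises bromide to a bromine atom, which adds to the alkyne carbon next to the carbonyl (future C3) and leaves the linear, aryl-stabilised vinyl radical 9 on the future C4. Radical 9 closes 5-exo-trig onto the ester-bearing ipso carbon of ring A (C4–C4a formed) to give spiro radical 10, whose spin rests on the two methoxy-bearing carbons ortho and para to the spiro centre and on the free C–H carbon; that spiro centre is racemic and transient, so no stereocentre remains in 12. Rearomatising β-scission of the spiro C–O bond releases acyloxyl radical 11, held cis to ring A, which re-adds to the neighbouring C–H carbon in a six-membered (formally 6-endo-trig) closure that forms O1–C8a and ring C, and one-electron oxidation with proton loss gives 12. This is the known radical addition/ipso-cyclisation/1,2-ester-migration cascade of aryl 3-arylpropiolates in its bromide–persulfate version. The step needs ipso attack over direct ortho attack (which would lead to the 5,6,8-isomer), a single migration terminus, and fragmentation of 10 faster than its oxidation and O-demethylation to a spirodienone; these are served in turn by the kinetic 5-exo preference with two methoxy groups stabilising 10, by the methoxy block on the other ortho carbon, and by a strictly anhydrous medium with bromide kept near one equivalent. The pivalate offers no weak C–H bond to bromine atoms and deactivates ring B towards Br2, and any stray nuclear bromination is erased in step 6.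

Step 6
Reactants: 12 3-bromo-5,7,8-trimethoxy-4-[4-methoxy-3-(pivaloyloxy)phenyl]coumarin
Product: 14 4-(3-hydroxy-4-methoxyphenyl)-5,7,8-trimethoxycoumarin, via debrominated pivalate 13 (not isolated)
Conditions: H2 (1 atm), 10% Pd/C, Et3N, EtOAc, rt; filter, concentrate; then K2CO3, MeOH, rt, N2; 1 M HCl
Reagents that add atoms: none
Why: Catalytic hydrodehalogenation cleaves the activated vinylic C3–Br bond (and any stray aryl C–Br left by step 5) under amine buffering without touching the hindered C3–C4 double bond, and only then is the aryl pivalate removed by carbonate-mediated transesterification, an order that keeps alkoxide away from the 3-bromocoumarin (which would ring-contract in a Perkin rearrangement) and lets any opened lactone reclose on acidification because the cinnamate stays Z.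

Compound list
1 | 2,4,5-trimethoxybenzaldehyde | COc1cc(OC)c(C=O)cc1OC | starting material
2 | 2,4,5-trimethoxyphenyl formate (not isolated) | COc1cc(OC)c(OC=O)cc1OC | intermediate
3 | 2,4,5-trimethoxyphenol | COc1cc(OC)c(O)cc1OC | intermediate
4 | 5-iodo-2-methoxyphenol | COc1ccc(I)cc1O | starting material
5 | 5-iodo-2-methoxyphenyl pivalate | COc1ccc(I)cc1OC(=O)C(C)(C)C | intermediate
6 | propiolic acid | C#CC(=O)O | starting material
7 | 3-[4-methoxy-3-(pivaloyloxy)phenyl]prop-2-ynoic acid | COc1ccc(C#CC(=O)O)cc1OC(=O)C(C)(C)C | intermediate
8 | 2,4,5-trimethoxyphenyl 3-[4-methoxy-3-(pivaloyloxy)phenyl]prop-2-ynoate | COc1cc(OC)c(OC(=O)C#Cc2ccc(OC)c(OC(=O)C(C)(C)C)c2)cc1OC | intermediate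
9 | 2-bromo-1-aryl-3-oxo-3-(2,4,5-trimethoxyphenoxy)prop-1-en-1-yl radical, aryl = 4-methoxy-3-(pivaloyloxy)phenyl (not isolated) | COc1cc(OC)c(OC(=O)C(Br)=[C]c2ccc(OC)c(OC(=O)C(C)(C)C)c2)cc1OC | intermediate
10 | 3-bromo-4-aryl-6,8,9-trimethoxy-2-oxo-1-oxaspiro[4.5]deca-3,6,9-trien-8-yl radical, racemic transient spiro centre (not isolated) | COC1=CC2(OC(=O)C(Br)=C2c3ccc(OC)c(OC(=O)C(C)(C)C)c3)C(OC)=C[C]1OC | intermediate
11 | (E)-2-bromo-3-aryl-3-(2,4,5-trimethoxyphenyl)acryloyloxyl radical, carboxyl cis to ring A (not isolated) | [O]C(=O)/C(Br)=C(\c1cc(OC)c(OC)cc1OC)c1ccc(OC)c(OC(=O)C(C)(C)C)c1 | intermediate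
12 | 3-bromo-5,7,8-trimethoxy-4-[4-methoxy-3-(pivaloyloxy)phenyl]coumarin | COc1ccc(-c2c(Br)c(=O)oc3c(OC)c(OC)cc(OC)c23)cc1OC(=O)C(C)(C)C | intermediate
13 | 5,7,8-trimethoxy-4-[4-methoxy-3-(pivaloyloxy)phenyl]coumarin (not isolated) | COc1ccc(-c2cc(=O)oc3c(OC)c(OC)cc(OC)c23)cc1OC(=O)C(C)(C)C | intermediate
14 | 4-(3-hydroxy-4-methoxyphenyl)-5,7,8-trimethoxycoumarin (3'-hydroxy-5,7,8,4'-tetramethoxy-4-phenylcoumarin) | COc1ccc(-c2cc(=O)oc3c(OC)c(OC)cc(OC)c23)cc1O | target

Total step count: 6. Longest linear sequence: 5 (steps 2, 3, 4, 5, 6, from 4).

Steps most likely to fail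

Step 5. The spiro radical may be oxidised and O-demethylated before it fragments, which dearomatises ring A. Direct ortho closure may also compete, and the very electron-rich ring A may suffer electron-transfer degradation or ring bromination before the cascade starts. The fallback sets out from 5 and comes back at 13. It gives up the cascade and joins ring B to a preformed coumarin by Suzuki–Miyaura coupling.
- Iodide 5 is borylated (B2pin2, Pd(dppf)Cl2, KOAc, dioxane, 80 °C) to 2-methoxy-5-(4,4,5,5-tetramethyl-1,3,2-dioxaborolan-2-yl)phenyl pivalate F1.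
- In parallel, purchased 2'-hydroxy-3',4',6'-trimethoxyacetophenone F2 is condensed with diethyl carbonate (NaH, toluene, reflux) to 4-hydroxy-5,7,8-trimethoxycoumarin F3.
- Tf2O/Et3N (CH2Cl2, 0 °C) turns F3 into 5,7,8-trimethoxy-2-oxo-2H-chromen-4-yl triflate F4.
- Coupling of F1 with F4 (Pd(PPh3)4, anhydrous K3PO4, dioxane, 80 °C) should give 13, which enters the second half of step 6.

Step 3. The product acid may decarboxylate under base and palladium and then couple a second time. Oxidative addition to the electron-rich iodide may be sluggish, and the pivaloyl group may be partly lost to DBU. The fallback sets out from 5 and comes back at 7, with the carboxyl group masked and the amidine base avoided. Iodide 5 is coupled with tert-butyl propiolate (Pd(PPh3)2Cl2, CuI, K2CO3, THF, 60 °C) to tert-butyl 3-[4-methoxy-3-(pivaloyloxy)phenyl]prop-2-ynoate F5. Brief acidolysis (CF3CO2H/CH2Cl2, 0 °C to rt) then frees acid 7 with the pivalate intact.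

Step 6. The C3–C4 double bond may be saturated. The catalyst may also be poisoned by sulfur or bromide residues, which would stall the hydrogenolysis, carry C–Br into the carbonate stage, and trigger ring contraction. The fallback sets out from 12 and comes back at 13. The bromine is removed by electron transfer from zinc dust in acetic acid (rt to 50 °C), an acidic medium in which neither the lactone nor the pivalate is opened. Compound 13 is then isolated and checked to be halogen-free before the carbonate methanolysis of step 6 is applied.

Further compounds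
F1 | step 5 | 2-methoxy-5-(4,4,5,5-tetramethyl-1,3,2-dioxaborolan-2-yl)phenyl pivalate | COc1ccc(B2OC(C)(C)C(C)(C)O2)cc1OC(=O)C(C)(C)C
F2 | step 5 | 2'-hydroxy-3',4',6'-trimethoxyacetophenone (purchased) | CC(=O)c1c(O)c(OC)c(OC)cc1OC
F3 | step 5 | 4-hydroxy-5,7,8-trimethoxycoumarin | O=c1cc(O)c2c(OC)cc(OC)c(OC)c2o1
F4 | step 5 | 5,7,8-trimethoxy-2-oxo-2H-chromen-4-yl trifluoromethanesulfonate | O=c1cc(OS(=O)(=O)C(F)(F)F)c2c(OC)cc(OC)c(OC)c2o1
F5 | step 3 | tert-butyl 3-[4-methoxy-3-(pivaloyloxy)phenyl]prop-2-ynoate | COc1ccc(C#CC(=O)OC(C)(C)C)cc1OC(=O)C(C)(C)C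
F0 | step 6 | none | none
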